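(All runs were generated by integration with constants of no real substance, and the scatter is random.)

| setting | larch | cedar | epsilon | delta |
|---|---|---|---|---|
| left-handed substrate | 1.1 M | 1.1 M | 1.1 M | 1.1 M |
| right-handed substrate | 1.1 M | 1.1 M | 1.1 M | 1.1 M |
| reagent | 1.1 M | 1.7 M | 2.20 M | 2.20 M |
| precatalyst | 1.1 mM | 1.1 mM | 1.1 mM | 1.1 mM |
| remark | run made earlier | run made earlier |  |  |
| time |  |  | 40 h | 60 h |

- larch (time / h: left-handed product / %, right-handed product / %, left-handed substrate / %): 5.00: 6.2, 1.7, 45.7; 10.0: 16.7, 2.0, 34.0; 15.0: 21.8, 4.9, 27.2; 20.0: 27.5, 3.6, 23.9; 25.0: 27.7, 5.9, 21.2
- cedar (time / h: left-handed product / %, right-handed product / %, left-handed substrate / %): 2.00: 3.4, 1.1, 47.1; 6.00: 13.0, 2.8, 36.9; 12.0: 27.6, 4.0, 20.7; 15.0: 28.8, 7.1, 17.1; 25.0: 37.7, 10.2, 10.4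

(readings scatter by 1 percentage point)

- free catalyst is single-handed; left-handed substrate and right-handed substrate are mirror images of each other, charged as a racemate, each of them at the stated concentration
- the numbers in the tables scatter with a standard deviation of 1 percentage point
- an excess is the difference of the two amounts in percent of their sum
- an excess is below zero if the other one leads

- which of the two ends with the higher excess of left-handed product over right-handed product in the product ("neither" if they lie within 2 percentage points) (epsilon / delta / neither)
- excess of left-handed product over right-handed product in the product at the end, epsilon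
- excess of left-handed product over right-handed product in the product at the end, delta

By the last readings, at 25.0 h in the larch run and 25.0 h in the cedar run, we can close the books on the left-handed half of the substrate charge. Each mole of reagent spent books one mole of product, so a mole of left-handed substrate should stand either as left-handed substrate or as left-handed product. The larch run books 21.2% and 27.7%, a gap of 1.1 percentage points; the cedar run books 10.4% and 37.7%, a gap of 1.9 points.

We enter the gaps as left-handed product turned into its mirror image. The zero of our scale is then the racemic product, and the net flow follows c(left-handed product) − c(right-handed product). Taking that difference as grown evenly from zero, we divide the summed gaps by its summed time integrals. This gives the leak constant λ, the fraction of the difference crossing per hour: 0.00487 h⁻¹. It is a rough reading, since the summed gap of 3 points carries a scatter of 2 points and the even growth is a simplification. Each crossing lowers one product and raises the other, so the excess decays at twice λ. Product laid down evenly has a mean age of half the time, which gives the factor exp(−λt), and product laid down entirely at the start gives exp(−2λt). The cedar run reached 27.6% of left-handed product by 12.0 h and added 10 points over the next 13.0 h, a faster rise early than late, so we expect a factor between the two.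

The forecast gives 49% for epsilon (range 43% to 56%) and 42% for delta (range 36% to 50%), with epsilon higher: “Longer time erodes the product excess”. Our own reckoning takes these as the excess of fresh product and applies the two factors, which gives lower values: between 33.2% and 40.3% for epsilon, and between 23.4% and 31.4% for delta, in the same order.

The simulation gives 40.5% for epsilon and 31.9% for delta, so epsilon ends higher.

    free catalyst + left-handed substrate ⇌ catalyst intermediate A (K = 2.30 M⁻¹, k = 43.0 M⁻¹ min⁻¹)
    free catalyst + right-handed substrate ⇌ catalyst intermediate B (K = 0.540 M⁻¹, k = 23.0 M⁻¹ min⁻¹)
    reagent + catalyst intermediate A → free catalyst + left-handed product (k = 1.80 M⁻¹ min⁻¹)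
    reagent + catalyst intermediate B → free catalyst + right-handed product (k = 0.810 M⁻¹ min⁻¹)
    left-handed product ⇌ right-handed product (k = 6.80 × 10⁻⁵ min⁻¹)
    precatalyst → free catalyst (k = 0.00450 min⁻¹)
    free catalyst → spent catalyst (k = 0.00120 min⁻¹)

Epsilon is not at rest at 40 h: free catalyst stands at 16.5% of its charge, with 38% of the reagent and 71% of the right-handed substrate left. Applying exp(−2λt) to its 40.5% over the further 20.0 h gives 33.3%, where delta stands at 31.9%. The same step to 4.0 d gives 23.5%, and the flask left that long stands at 22.7%. At 400 h, spent catalyst is 100%, left-handed product 33.7%, right-handed product 32.4%, and the excess 1.88%.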